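The target is a diarylmethane whose monobrominated ring (ring A, numbered as a phenol: OH on C1, Br on C2, CH2 on C4) has its oxygen para to the benzylic carbon. This 1,4-pattern is exploited by a Diels–Alder benzannulation: a 1-methoxy-3-silyloxybutadiene delivers C1, C2, C3 and C6 of ring A, and the alkyne of an aryl ethynyl ketone delivers C4 and C5. One operation forms C3–C4 and C5–C6, aromatises ring A by loss of methanol and unveils its phenol. The precursor is the terminal ynone of the 3,5-dibromo-4-methoxyphenyl ring B, which already holds both bromines. Monobromination, carbonyl deoxygenation and demethylation complete the route.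

Key step: step 3

Assumption: the target has no stereocentre and no stereogenic axis and is therefore achiral, so no enantiocontrol is needed; the chiral intermediates 3, 6 and 10 are racemates whose stereocentres are removed later in the route.

Step 1
Reactants: 1 3,5-dibromo-4-methoxybenzaldehyde; 2 ethynylmagnesium bromide
Product: 3 rac-1-(3,5-dibromo-4-methoxyphenyl)prop-2-yn-1-ol
Conditions: 2 (1.3 equiv, 0.5 M in THF), THF, 0 °C → rt; sat. aq NH4Cl
Reagents that add atoms: none
Why: Grignard 1,2-addition of the alkynylmagnesium reagent to the aromatic aldehyde, which is too weakly basic and too slow in halogen–metal exchange to disturb the aryl bromides; the carbinol centre forms as a racemate without control and is erased by the oxidation in step 2.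

Step 2
Reactants: 3 rac-1-(3,5-dibromo-4-methoxyphenyl)prop-2-yn-1-ol
Product: 4 1-(3,5-dibromo-4-methoxyphenyl)prop-2-yn-1-one
Conditions: activated MnO2 (15 equiv), CH2Cl2, rt
Reagents that add atoms: none
Why: MnO2 oxidation of a benzylic and propargylic alcohol to the conjugated ketone proceeds under neutral, non-nucleophilic conditions, which the Michael-sensitive terminal ynone should tolerate.

Step 3
Reactants: 4 1-(3,5-dibromo-4-methoxyphenyl)prop-2-yn-1-one; 5 (E)-1-methoxy-3-(trimethylsilyloxy)buta-1,3-diene
Product: 8 (3,5-dibromo-4-methoxyphenyl)(4-hydroxyphenyl)methanone, via cyclohexadiene cycloadduct 6 (not isolated), via aryl trimethylsilyl ether 7 (not isolated)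
Conditions: 5 (1.5 equiv), toluene, rt → 80 °C; then 1 M HCl, THF, rt
Reagents that add atoms: none
Why: The electron-rich diene 5 should add across the C≡C bond of the electron-poor ynone 4 in a concerted but asynchronous normal-demand Diels–Alder reaction, the bond between the CH2 terminus of the diene and the terminal alkyne carbon forming ahead of the other, to give cyclohexa-1,4-diene 6. The closest known reaction type is the benzannulation of 1-methoxy-3-silyloxybutadienes with propiolates and alkynyl ketones, which delivers 4-hydroxybenzoates and 4-acylphenols. Ring A is closed by the [4+2] cycloaddition itself, both new sigma bonds (C3–C4 and C5–C6) being made suprafacially on the s-cis diene in one intermolecular event. Aromatisation then drives 1,4-elimination of methanol from 6 to aryl silyl ether 7, which dilute acid hydrolyses to phenol 8; the only new stereocentre, the methoxy-bearing sp3 carbon of 6, forms as a racemate without control and is destroyed in this elimination. The selectivity required is regiochemical (acyl para, not meta, to oxygen), and it is secured by the polarisation of both partners: the largest HOMO coefficient lies on the CH2 terminus of the diene, pushed by both oxygen donors, and the largest LUMO coefficient on the unsubstituted β-carbon of the ynone. Chemoselectivity follows from the substrate design, since the aryl bromides and the methyl ether are inert to heat and dilute acid and 4 has no acidic OH that would protonate the diene.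

Step 4
Reactants: 8 (3,5-dibromo-4-methoxyphenyl)(4-hydroxyphenyl)methanone
Product: 9 (3-bromo-4-hydroxyphenyl)(3,5-dibromo-4-methoxyphenyl)methanone
Conditions: NBS (1.0 equiv), p-TsOH·H2O (10 mol %), MeOH, rt
Reagents that add atoms: N-bromosuccinimide, O=C1CCC(=O)N1Br
Why: Electrophilic aromatic bromination of a para-substituted phenol can only go ortho to the hydroxyl of ring A, is slowed after the first bromine by that bromine and the ketone, finds no free ortho or para position on ring B, and is run before the benzylic CH2 exists.

Step 5
Reactants: 9 (3-bromo-4-hydroxyphenyl)(3,5-dibromo-4-methoxyphenyl)methanone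
Product: 11 2-bromo-4-[(3,5-dibromo-4-methoxyphenyl)methyl]phenol, via benzhydrol 10 (not isolated)
Conditions: Et3SiH (3 equiv), TFA, 0 °C → 50 °C
Reagents that add atoms: none
Why: Ionic hydrogenation, in which the protonated diaryl ketone and then the benzhydryl cation from alcohol 10, both stabilised by the para-hydroxyphenyl ring, each take hydride from the silane, should give the CH2 group without touching the C–Br bonds; the transient carbinol centre of 10 is racemic and is removed in the same pot.

Step 6
Reactants: 11 2-bromo-4-[(3,5-dibromo-4-methoxyphenyl)methyl]phenol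
Product: 12 2,6-dibromo-4-[(3-bromo-4-hydroxyphenyl)methyl]phenol
Conditions: BBr3 (3 equiv), CH2Cl2, −78 °C → rt; then H2O
Reagents that add atoms: none
Why: Lewis acid ether cleavage, in which boron binds the methoxy oxygen and bromide attacks the methyl group by SN2, should proceed readily on the twisted di-ortho-bromo anisole and leave the diarylmethane and aryl bromides intact at or below room temperature.

Compound list
1 | 3,5-dibromo-4-methoxybenzaldehyde | COc1c(Br)cc(C=O)cc1Br | starting material
2 | ethynylmagnesium bromide | C#C[Mg]Br | starting material
3 | rac-1-(3,5-dibromo-4-methoxyphenyl)prop-2-yn-1-ol | COc1c(Br)cc(cc1Br)C(O)C#C | intermediate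
4 | 1-(3,5-dibromo-4-methoxyphenyl)prop-2-yn-1-one | COc1c(Br)cc(cc1Br)C(=O)C#C | intermediate
5 | (E)-1-methoxy-3-(trimethylsilyloxy)buta-1,3-diene | CO/C=C/C(=C)O[Si](C)(C)C | starting material
6 | rac-(3,5-dibromo-4-methoxyphenyl)[6-methoxy-4-(trimethylsilyloxy)cyclohexa-1,4-dien-1-yl]methanone | COC1C=C(O[Si](C)(C)C)CC=C1C(=O)c1cc(Br)c(OC)c(Br)c1 | intermediate
7 | (3,5-dibromo-4-methoxyphenyl)[4-(trimethylsilyloxy)phenyl]methanone | COc1c(Br)cc(cc1Br)C(=O)c1ccc(O[Si](C)(C)C)cc1 | intermediate
8 | (3,5-dibromo-4-methoxyphenyl)(4-hydroxyphenyl)methanone | COc1c(Br)cc(cc1Br)C(=O)c1ccc(O)cc1 | intermediate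
9 | (3-bromo-4-hydroxyphenyl)(3,5-dibromo-4-methoxyphenyl)methanone | COc1c(Br)cc(cc1Br)C(=O)c1ccc(O)c(Br)c1 | intermediate
10 | rac-2-bromo-4-[(3,5-dibromo-4-methoxyphenyl)(hydroxy)methyl]phenol | COc1c(Br)cc(cc1Br)C(O)c1ccc(O)c(Br)c1 | intermediate
11 | 2-bromo-4-[(3,5-dibromo-4-methoxyphenyl)methyl]phenol | COc1c(Br)cc(Cc2ccc(O)c(Br)c2)cc1Br | intermediate
12 | 2,6-dibromo-4-[(3-bromo-4-hydroxyphenyl)methyl]phenol | Oc1ccc(Cc2cc(Br)c(O)c(Br)c2)cc1Br | target

Total step count: 6. Longest linear sequence: 6 steps (1 → 12).

Steps most likely to fail

1. Step 3 (key step). What may go wrong: oligomerisation of the terminal ynone on heating, premature hydrolysis of the silyl enol ether of the diene, or open-chain Mukaiyama–Michael addition without ring closure, each of which would erode the benzannulation. Fallback: the diaryl ketone is assembled by carbonyl addition instead of cycloaddition. Setting out from aldehyde 1, commercial 4-(oxan-2-yloxy)phenylmagnesium bromide (0.5 M in THF, 0 °C) should add to give the carbinol (3,5-dibromo-4-methoxyphenyl)[4-(oxan-2-yloxy)phenyl]methanol F1 as a mixture of diastereomers. MnO2 in CH2Cl2 should oxidise it to rac-(3,5-dibromo-4-methoxyphenyl)[4-(oxan-2-yloxy)phenyl]methanone F2. PPTS in MeOH at rt should then remove the tetrahydropyranyl acetal, and the fallback comes back to the route at 8.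

2. Step 5. What may go wrong: insufficient protonation and ionisation of the bromine-deactivated ketone in TFA, so that reduction stalls at the alcohol stage, or capture of the benzhydryl cation by a phenol ring of a second molecule (Friedel–Crafts oligomerisation). Fallback: the two hydride transfers are separated and the first is made nucleophilic. Setting out from 9, NaBH4 in THF/MeOH at 0 °C should give benzhydrol 10, now isolated. Deoxygenation of 10 with Et3SiH and BF3·OEt2 in CH2Cl2/MeCN at −20 °C, where the alcohol ionises easily and the cation is quenched cold and dilute, should bring the fallback back to the route at 11. No compound outside the list is made (F0).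

3. Step 4. What may go wrong: over-bromination at the second position ortho to the hydroxyl, or incomplete conversion, leaving mixtures of un-, mono- and dibrominated ketones that are hard to separate. Fallback: bromination is moved to an anisole, where it is self-limiting. Setting out from 8, MeI and K2CO3 in DMF should give (3,5-dibromo-4-methoxyphenyl)(4-methoxyphenyl)methanone F3. Br2 in AcOH at 50 °C should brominate once, ortho to the new methoxy group, to give (3-bromo-4-methoxyphenyl)(3,5-dibromo-4-methoxyphenyl)methanone F4, because a second substitution on an acyl-deactivated ortho-bromoanisole is very slow. Et3SiH in TFA should reduce the ketone to 1,3-dibromo-5-[(3-bromo-4-methoxyphenyl)methyl]-2-methoxybenzene F5. Excess BBr3 in CH2Cl2 should cleave both methyl ethers, and the fallback comes back to the route at the target 12.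

Further compounds
F1 | step 3 | (3,5-dibromo-4-methoxyphenyl)[4-(oxan-2-yloxy)phenyl]methanol, mixture of diastereomers | COc1c(Br)cc(cc1Br)C(O)c1ccc(OC2CCCCO2)cc1
F2 | step 3 | rac-(3,5-dibromo-4-methoxyphenyl)[4-(oxan-2-yloxy)phenyl]methanone | COc1c(Br)cc(cc1Br)C(=O)c1ccc(OC2CCCCO2)cc1
F0 | step 5 | none | none
F3 | step 4 | (3,5-dibromo-4-methoxyphenyl)(4-methoxyphenyl)methanone | COc1ccc(cc1)C(=O)c1cc(Br)c(OC)c(Br)c1
F4 | step 4 | (3-bromo-4-methoxyphenyl)(3,5-dibromo-4-methoxyphenyl)methanone | COc1ccc(cc1Br)C(=O)c1cc(Br)c(OC)c(Br)c1
F5 | step 4 | 1,3-dibromo-5-[(3-bromo-4-methoxyphenyl)methyl]-2-methoxybenzene | COc1ccc(Cc2cc(Br)c(OC)c(Br)c2)cc1Br
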